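The runs are calculated for substances that don't exist.

For the late times asked here, start from the last readings of the delta run, and look at the ratio of target to intermediate there.

| flask | starting material | temperature | remark | time |
|---|---|---|---|---|
| delta | 0.075 M | 25 °C | run made earlier |  |
| dawn | 0.050 M | 25 °C |  | 20 min |
| summer | 0.050 M | 50 °C |  | 20 min |
| winter | 0.050 M | 100 °C |  | 20 min |
| spring | 0.050 M | 75 °C |  | 20 min |

delta run (percent of the starting material charged)

| time / min | intermediate / % | target / % | starting material / % |
|---|---|---|---|
| 0.500 | 13 | 0 | 84 |
| 0.667 | 11 | 4 | 78 |
| 1.00 | 15 | 4 | 72 |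
| 1.50 | 26 | 4 | 58 |
| 2.50 | 26 | 11 | 43 |
| 4.00 | 28 | 18 | 24 |
| 6.00 | 19 | 27 | 12 |

(readings scatter by 1.5 percentage points)

- the earlier runs do not show what temperature does; that part of a forecast is a guess

- the best flask by amount of intermediate, in percent of the starting material charged; "all alike" if 1.5 percentage points covers them all (dawn / summer / winter / spring / all alike)
- amount of intermediate at the end, in percent of the starting material charged, dawn
- amount of intermediate at the end, in percent of the starting material charged, summer
- amount of intermediate at the end, in percent of the starting material charged, winter
- amount of intermediate at the end, in percent of the starting material charged, spring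

Build the flask one step at a time. Take the main step first: starting material goes to intermediate. Starting material falls from 84% to 12% between 0.500 min and 6.00 min, so its first-order constant k_A reads 0.354 min⁻¹. With this step alone, dawn would hold 99.9% intermediate at 20 min.

Now add intermediate to target, one way. Over the last interval the target gains 9 percentage points, so its constant k_P reads 0.191 min⁻¹. Dawn then drops to 4.55%.

Now let that step run back. The net flow from intermediate to target is then a forward rate minus a back rate, and when the two match, target over intermediate stands at the equilibrium ratio of the step. The delta run reads this ratio as 0.643 at 4.00 min and 1.42 at 6.00 min. Call the last reading ρ, the running ratio of target to intermediate. While the ratio climbs, the flask is still moving. Once it stands, intermediate equals target divided by it, not zero.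

The rest of the flask is unseen: 42.0% of the charge is missing at 6.00 min. Suppose the converted material keeps its last split. Dawn then holds about 21.6%, and less if the ratio climbs on. So I expect dawn between 4.55% and 21.6%. These runs do not show how heat moves the ratio, so summer, spring and winter stay a guess, and they need not reach zero.

The forecast gives 1.5%, 0.1%, 0% and 0% for dawn, summer, winter and spring, hence all alike, on the ground that “Heating should only speed up consumption”, and its dawn figure lies below my range.

The flasks give 8.41%, 8.19%, 36.7% and 20.5% in that order, so the best is winter.

    starting material → intermediate (k = 0.297 min⁻¹, Ea = 77.0 kJ mol⁻¹)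
    intermediate ⇌ target (K = 4.75, k = 0.288 min⁻¹, Ea = 90.0 kJ mol⁻¹, ΔH = −21.0 kJ mol⁻¹)
    intermediate ⇌ isomer of the product A (K = 2.10, k = 0.152 min⁻¹, Ea = 87.0 kJ mol⁻¹, ΔH = −85.0 kJ mol⁻¹)
    starting material + intermediate → side product (k = 0.918 M⁻¹ min⁻¹, Ea = 66.0 kJ mol⁻¹)
    starting material ⇌ dormant form (K = 0.490, k = 0.0634 min⁻¹, Ea = 89.0 kJ mol⁻¹, ΔH = 33.0 kJ mol⁻¹)
    target ⇌ isomer of the product B (K = 7.41, k = 0.0851 min⁻¹, Ea = 84.0 kJ mol⁻¹, ΔH = −26.0 kJ mol⁻¹)
    (constants at 25 °C)

In winter at the asked time, intermediate has a half-life of 0.24 s by the forward rate of the path to isomer of the product A alone, shorter than the 20 min of the run. Winter intermediate reads 36.7% after 10.0 min and 36.7% after 200 min, the picture of thermodynamic control, and the winter ratio of target to intermediate is 0.865, lower than the delta reading ρ.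

Take the neighbour of winter, the same flask run at 125 °C, which ends with 29.4% target. That target divided by ρ gives 20.7% intermediate there. The computed flask holds 52.0%, a ratio of 0.566.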